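The trap in this flask is to let dissolved material fall at once into its equilibrium proportions, which hurries target along.

solid substrate 0.40 M; time 50 s

    starting material ⇌ target (K1 = 0.34, k1 = 0.056 /s)
    target ⇌ isomer of the product (K2 = 0.92, k2 = 0.11 /s)
    solid substrate ⇌ starting material, rate k3*(cs3 - [starting material]) while solid is left; crystals form when [starting material] > cs3 (cs3 = 0.21 M, k3 = 0.070 /s)

- how much target there is at 50 s, in percent of the solid substrate charged
- concentration of starting material in solution at 50 s, in percent of saturation

- solid, in amounts per volume of the solution: solid substrate
- at the start none of the solid substrate is in solution
- starting material means what is dissolved; the solid is not counted in it
- run time (flask): 50 s

Starting material heads for saturation, with target and isomer of the product following, so the solution can hold 86.8% of the charge, less than the whole charge. Solid therefore stays, and target has a ceiling of 17.8% of the charge.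

The solid delivers in proportion to the gap below saturation. The area of that gap, divided by saturation, gives starting material a mean time of 23.6 s. Replacing the curve by one exponential with that mean, and taking the split as instant (a pre-equilibrium), puts starting material at 88.0% of saturation and target at 15.7% of the charge by 50 s.

That instant split is the weak link. The relaxation half-lives of the two steps, each taken alone, are 3.14 s and 3.02 s and look short against 50 s, but target and isomer of the product form a pool filled through the first step, and filling it adds a mean delay of 11.7 s, longer than either half-life and about half of the mean time of starting material. The two times add to 35.3 s: target's mean wait, the area between its curve and its ceiling divided by that ceiling. One exponential with this mean gives 13.5% of the charge as target, while starting material remains reckoned at 88.0% of saturation.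

The forecast, a little apart from this reckoning, gives 13.7% and 86%, arguing “so some solid always remains and the system stays linear”.

The flask gives 13.7% and 86.1%. Its target moves by 5 points when the reading comes forward to 24.3 s, and the mean wait puts target there at 8.86% of the charge.

Left until 2.0 min, the same flask should by the mean wait hold 17.2% as target. That neighbour shows 17.4%, with 15.2% of the charge still solid.

The numbers were drawn at random within sensible limits; the result is computed.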